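**Plan**

- Retrosynthesis: on ring B (the perbrominated ring; B1 = ether carbon, B2 = hydroxyl carbon, B3–B6 = bromine) the B2–OH bond is traced back to B2–I. The B1–O(aryl) and B2–I bonds are then cut together.
- This double cut is possible because ring B has two different heteroatoms on neighbouring carbons and bromine on the other four. That is the substitution pattern left by the symmetrical 3,4,5,6-tetrabromobenzyne when it takes up the phenoxide of ring A and an iodine donor.
- Forward: no ring is formed. Ring B is armed as an ortho-silyl triflate (steps 1–3), ring A is trimmed to 3,5-dibromo-2-methoxyphenol (steps 4–5), the rings are joined in step 6, and step 7 converts C–I into C–OH.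
- Stereochemistry: the target has no stereogenic element, so nothing has to be set.

Key step: step 6

Remark: ring A is the dibromomethoxyphenyl ring and ring B the perbrominated ring; equivalents, temperatures and times are proposals.

**Step 1**
Reactants: 1 pentabromophenol
Product: 2 trimethyl(pentabromophenoxy)silane
Conditions: (Me3Si)2NH (0.6 equiv), THF, reflux; evaporation under argon, used crude
Reagents that add atoms: hexamethyldisilazane, C[Si](C)(C)N[Si](C)(C)C
Why: O-silylation of a phenol with hexamethyldisilazane is standard silyl ether formation; the acidic phenol should react readily, only ammonia is lost, and the moisture-sensitive ether can be carried on without aqueous work-up.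

**Step 2**
Reactants: 2 trimethyl(pentabromophenoxy)silane
Product: 5 2,3,4,5-tetrabromo-6-(trimethylsilyl)phenol, via ortho-lithio silyl ether 3 (not isolated), via lithium silylphenoxide 4 (not isolated)
Conditions: n-BuLi (0.95 equiv, added over 1 h), THF, −78 °C; AcOH, −78 °C → rt
Reagents that add atoms: none
Why: Bromine–lithium exchange followed by anionic 1,3 O→C silyl migration (retro-Brook rearrangement) is the standard entry to ortho-silylphenols; only the aryllithium next to oxygen can pass silicon irreversibly to carbon, and with n-BuLi kept just below one equivalent the remaining bromide shuttles bromine and lithium between ring positions at −78 °C, so lithio isomers formed elsewhere should drain through 3 into 4 before they can lose LiBr.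

**Step 3**
Reactants: 5 2,3,4,5-tetrabromo-6-(trimethylsilyl)phenol
Product: 6 2,3,4,5-tetrabromo-6-(trimethylsilyl)phenyl trifluoromethanesulfonate
Conditions: Tf2O, pyridine, CH2Cl2, 0 °C
Reagents that add atoms: trifluoromethanesulfonic anhydride, O=S(=O)(OS(=O)(=O)C(F)(F)F)C(F)(F)F
Why: O-triflation of a phenol with Tf2O and pyridine; the acidic phenol is sulfonylated at oxygen, and the electron-poor aryl–silicon bond should survive these fluoride-free conditions.

**Step 4**
Reactants: 7 3,5-dibromosalicylaldehyde (3,5-dibromo-2-hydroxybenzaldehyde)
Product: 8 3,5-dibromo-2-methoxybenzaldehyde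
Conditions: MeI, K2CO3, DMF, rt
Reagents that add atoms: iodomethane, CI
Why: Williamson O-methylation of an acidic phenol; the phenoxide is the only nucleophile present and the aldehyde is inert to these conditions.

**Step 5**
Reactants: 8 3,5-dibromo-2-methoxybenzaldehyde
Product: 10 3,5-dibromo-2-methoxyphenol, via aryl formate 9 (not isolated)
Conditions: mCPBA, CH2Cl2, 40 °C; then MeOH, Et3N, rt
Reagents that add atoms: 3-chloroperoxybenzoic acid, OOC(=O)c1cccc(Cl)c1
Why: Baeyer–Villiger (Dakin-type) oxidation of an ortho-alkoxybenzaldehyde, in which the aryl group with the ortho methoxy donor migrates in the Criegee adduct to give formate 9, followed by amine-catalysed transesterification of the labile aryl formate with methanol; the oxygen enters exactly at the former formyl carbon, so the substitution pattern of ring A is fixed.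

**Step 6**
Reactants: 6 2,3,4,5-tetrabromo-6-(trimethylsilyl)phenyl trifluoromethanesulfonate; 10 3,5-dibromo-2-methoxyphenol; 11 nonafluoro-1-iodobutane
Product: 15 1,2,3,4-tetrabromo-5-(3,5-dibromo-2-methoxyphenoxy)-6-iodobenzene, via caesium phenoxide 12 (not isolated), via tetrabromobenzyne 13 (not isolated), via arylcaesium adduct 14 (not isolated)
Conditions: 10 (1.5 equiv), CsOH·H2O (1.5 equiv), MeOH, then evaporation from PhMe to dryness; 11 (5 equiv), CsF (2 equiv), 18-crown-6 (2 equiv), THF, −20 °C, dark; 6 (1.0 equiv) added over 2 h, then → 0 °C
Reagents that add atoms: none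
Why: Fluoride attacks silicon of 6 and triflate leaves in step with it, so aryne 13 arises without a free aryl anion that the iodine donor could intercept; phenoxide 12 adds to one aryne carbon (B1–O bond) and the arylcaesium 14 attacks iodine of 11 halophilically (B2–I bond), the perfluorobutyl anion then collapsing to octafluorobut-1-ene and CsF. The closest known reaction type is the three-component coupling of an aryne with a heteroatom nucleophile and an electrophilic halogen donor, combined with the established O-arylation of phenols by arynes from ortho-silyl triflates. No ring closes and no stereocentre is formed. Regiochemistry is not in question, because both carbons flanking the triple bond carry bromine and the two aryne termini are therefore equivalent, while four inductively withdrawing bromines should make the aryne electrophilic enough for the hindered, weakly basic phenoxide. The selectivity needed is iodination of 14 ahead of its protonation and ahead of loss of the neighbouring bromide; a proton-free medium with dried, preformed phenoxide, a fivefold excess of the soluble iodine donor, slow addition of 6 at low temperature and exclusion of light (which could start radical perfluoroalkylation of the phenoxide) are meant to secure it.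

**Step 7**
Reactants: 15 1,2,3,4-tetrabromo-5-(3,5-dibromo-2-methoxyphenoxy)-6-iodobenzene
Product: 18 2,3,4,5-tetrabromo-6-(3,5-dibromo-2-methoxyphenoxy)phenol, via arylmagnesium chloride 16 (not isolated), via dimethyl arylboronate 17 (not isolated)
Conditions: iPrMgCl·LiCl (1.05 equiv), THF, −78 °C, 15 min; B(OMe)3 (3 equiv), −78 → 0 °C; AcOH, 30% H2O2, 0 °C → rt
Reagents that add atoms: hydrogen peroxide, OO
Why: Iodine–magnesium exchange with the turbo-Grignard reagent, which at −78 °C should be far faster at the C–I bond flanked by oxygen and bromine than at any C–Br bond, then borylation of 16 and oxidative 1,2-shift of the aryl group from boron to oxygen under acidic peroxide conditions that avoid base-induced protodeboronation of the electron-poor, doubly ortho-substituted boronate 17.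

**Compound list**

1 | pentabromophenol | Oc1c(Br)c(Br)c(Br)c(Br)c1Br | starting material
2 | trimethyl(pentabromophenoxy)silane | C[Si](C)(C)Oc1c(Br)c(Br)c(Br)c(Br)c1Br | intermediate
3 | [2,3,4,5-tetrabromo-6-(trimethylsilyloxy)phenyl]lithium | [Li]c1c(O[Si](C)(C)C)c(Br)c(Br)c(Br)c1Br | intermediate
4 | lithium 2,3,4,5-tetrabromo-6-(trimethylsilyl)phenoxide | [Li+].[O-]c1c([Si](C)(C)C)c(Br)c(Br)c(Br)c1Br | intermediate
5 | 2,3,4,5-tetrabromo-6-(trimethylsilyl)phenol | Oc1c([Si](C)(C)C)c(Br)c(Br)c(Br)c1Br | intermediate
6 | 2,3,4,5-tetrabromo-6-(trimethylsilyl)phenyl trifluoromethanesulfonate | C[Si](C)(C)c1c(OS(=O)(=O)C(F)(F)F)c(Br)c(Br)c(Br)c1Br | intermediate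
7 | 3,5-dibromosalicylaldehyde (3,5-dibromo-2-hydroxybenzaldehyde) | O=Cc1cc(Br)cc(Br)c1O | starting material
8 | 3,5-dibromo-2-methoxybenzaldehyde | COc1c(Br)cc(Br)cc1C=O | intermediate
9 | 3,5-dibromo-2-methoxyphenyl formate | COc1c(Br)cc(Br)cc1OC=O | intermediate
10 | 3,5-dibromo-2-methoxyphenol | COc1c(Br)cc(Br)cc1O | intermediate
11 | nonafluoro-1-iodobutane | FC(F)(F)C(F)(F)C(F)(F)C(F)(F)I | starting material
12 | caesium 3,5-dibromo-2-methoxyphenoxide | [Cs+].[O-]c1cc(Br)cc(Br)c1OC | intermediate
13 | 3,4,5,6-tetrabromobenzyne (1,2,3,4-tetrabromo-5,6-didehydrobenzene) | BrC1=C(Br)C(Br)=C(Br)C#C1 | intermediate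
14 | [2,3,4,5-tetrabromo-6-(3,5-dibromo-2-methoxyphenoxy)phenyl]caesium | COc1c(Br)cc(Br)cc1Oc1c([Cs])c(Br)c(Br)c(Br)c1Br | intermediate
15 | 1,2,3,4-tetrabromo-5-(3,5-dibromo-2-methoxyphenoxy)-6-iodobenzene | COc1c(Br)cc(Br)cc1Oc1c(I)c(Br)c(Br)c(Br)c1Br | intermediate
16 | [2,3,4,5-tetrabromo-6-(3,5-dibromo-2-methoxyphenoxy)phenyl]magnesium chloride | COc1c(Br)cc(Br)cc1Oc1c([Mg]Cl)c(Br)c(Br)c(Br)c1Br | intermediate
17 | dimethyl [2,3,4,5-tetrabromo-6-(3,5-dibromo-2-methoxyphenoxy)phenyl]boronate | COB(OC)c1c(Oc2cc(Br)cc(Br)c2OC)c(Br)c(Br)c(Br)c1Br | intermediate
18 | 2,3,4,5-tetrabromo-6-(3,5-dibromo-2-methoxyphenoxy)phenol | COc1c(Br)cc(Br)cc1Oc1c(O)c(Br)c(Br)c(Br)c1Br | target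

**Step count**

Total steps: 7. Longest linear sequence: 5 (steps 1, 2, 3, 6, 7); steps 4 and 5 form the second branch.

**Steps most likely to fail**

1. Step 6. Several processes compete with iodine transfer:
   - the aryl anion may expel the neighbouring bromide and open a second aryne, leading to oligomers;
   - it may pick up a proton instead of iodine;
   - the phenoxide may attack sulfur of the electron-poor triflate and strip the triflyl group;
   - part of the phenoxide may be consumed by the perfluorobutene that is released.

   Fallback: it sets out from 6 and 10. With free phenol 10 and CsF in MeCN at room temperature the aryne is simply O-arylated, the aryl anion being protonated at once by the phenol, to give 1,2,3,4-tetrabromo-5-(3,5-dibromo-2-methoxyphenoxy)benzene F1. Its only ring B hydrogen, flanked by the ether oxygen and a bromine on the most electron-poor ring, is then removed with (2,2,6,6-tetramethylpiperidyl)magnesium chloride–lithium chloride (TMPMgCl·LiCl) in THF at −40 °C. This directed magnesiation gives arylmagnesium chloride 16, where the fallback rejoins the route inside step 7 (borylation and oxidation to 18).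

2. Step 2. Three processes threaten it:
   - exchange may take place at a bromine remote from oxygen, and such a lithio isomer could lose LiBr if equilibration is slow;
   - n-BuLi or an aryllithium may attack silicon of the very labile aryl silyl ether, causing desilylation or intermolecular C-silylation;
   - the ortho-lithio species may eliminate before silicon migrates.

   Fallback: it sets out from 1. Alkylation with chloromethyl methyl ether and iPr2NEt in CH2Cl2 gives 1,2,3,4,5-pentabromo-6-(methoxymethoxy)benzene F2. Bromine–magnesium exchange with iPrMgCl·LiCl in THF at −40 °C, steered to an ortho bromine by chelation of magnesium to the acetal oxygens, gives [2,3,4,5-tetrabromo-6-(methoxymethoxy)phenyl]magnesium chloride F3, which is stable towards elimination at this temperature. Quenching with Me3SiCl (warming to rt) gives [2,3,4,5-tetrabromo-6-(methoxymethoxy)phenyl]trimethylsilane F4. Cleavage of the acetal with HCl in MeOH returns to the route at 5.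

3. Step 7. Three processes threaten it:
   - the exchange may spill over to a C–Br bond of the perbrominated ring;
   - the doubly ortho-substituted, electron-poor arylmagnesium may be captured only slowly by the borate;
   - boron may be lost by protonolysis before the oxidative shift occurs.

   Fallback: it sets out from arylmagnesium chloride 16. Direct oxygen transfer from tert-butyl peroxybenzoate in THF at −78 → 0 °C gives 1,2,3,4-tetrabromo-5-tert-butoxy-6-(3,5-dibromo-2-methoxyphenoxy)benzene F5, with no boron intermediate. Cleavage of the tert-butyl ether with CF3CO2H in CH2Cl2 at rt gives 18.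

**Further compounds**

F1 | step 6 | 1,2,3,4-tetrabromo-5-(3,5-dibromo-2-methoxyphenoxy)benzene | COc1c(Br)cc(Br)cc1Oc1cc(Br)c(Br)c(Br)c1Br
F2 | step 2 | 1,2,3,4,5-pentabromo-6-(methoxymethoxy)benzene | COCOc1c(Br)c(Br)c(Br)c(Br)c1Br
F3 | step 2 | [2,3,4,5-tetrabromo-6-(methoxymethoxy)phenyl]magnesium chloride | COCOc1c([Mg]Cl)c(Br)c(Br)c(Br)c1Br
F4 | step 2 | [2,3,4,5-tetrabromo-6-(methoxymethoxy)phenyl]trimethylsilane | COCOc1c([Si](C)(C)C)c(Br)c(Br)c(Br)c1Br
F5 | step 7 | 1,2,3,4-tetrabromo-5-tert-butoxy-6-(3,5-dibromo-2-methoxyphenoxy)benzene | COc1c(Br)cc(Br)cc1Oc1c(OC(C)(C)C)c(Br)c(Br)c(Br)c1Br
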